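The pitfall is to step a scheme through by hand for each flask before asking where each flask must end.

| flask | first end groups | second end groups | remark | time |
|---|---|---|---|---|
| winter | 0.0095 M | 0.0108 M | run made earlier |  |
| midnight | 0.045 M | 0.0108 M | run made earlier |  |
| larch | 0.020 M | 0.0108 M |  | 10 h |
| elm | 0.050 M | 0.0108 M |  | 10 h |
| cedar | 0.0080 M | 0.0108 M |  | 10 h |
| maple | 0.040 M | 0.0108 M |  | 10 h |
| ash | 0.012 M | 0.0108 M |  | 10 h |

| run | time / h | links / % |
|---|---|---|
| winter | 0.417 | 9.0 |
| winter | 1.00 | 19.9 |
| winter | 2.00 | 29.4 |
| winter | 5.00 | 42.8 |
| midnight | 0.667 | 10.4 |
| midnight | 2.00 | 17.6 |
| midnight | 3.00 | 17.1 |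
| midnight | 5.00 | 16.6 |

(standard deviation of a reading: 0.5 percentage points)

- the earlier runs were read with a standard deviation of 0.5 percentage points

1. the flasks by amount of links, in percent of the first end groups charged, highest first, at 10 h (larch / elm / cedar / maple / ash)
2. the same order at 40 h (larch / elm / cedar / maple / ash)
3. the amount of links, in percent of the first end groups charged of the flask you put first, at 10 h
4. the amount of links, in percent of the first end groups charged of the flask you put last, at 10 h

Let r be the second end groups charged per first end group charged. I assume one link takes one of each, so the full charge of links is the smaller of 1 and r.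

Take first the fast extreme, a flask already at its end. The midnight run has r = 0.240, and its last readings barely drift, from 17.6% to 16.6%. Divide the last reading by r:

s = 0.692

This is the kept share: links held at the end per unit of the smaller charge. In elm, r is 0.216, so second end groups are the limiting reagent:

elm: s × r = 14.9%

Cedar has r = 1.35, so my estimate of its end is s, 69.2%. The midnight readings were still drifting down, so I hold this as a high estimate.

The slow extreme is cedar frozen at the last winter reading, 42.8%. Cedar has less first end groups than winter and runs longer, so I place it between these two values. Near-equal charges suggest a hyperbola, y = s·t/(t + τ). Winter gives the approach time: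

τ = 3.08 h

cedar at 10 h: 52.9%

Cedar has a larger r than elm, and this reckoning gives it the higher end, so I rank the flasks by r at both times.

The forecast gives cedar > ash > larch > maple > elm at 10 h and cedar > ash > larch > maple > elm at 40 h, with top 51% and low 14%. Its ground is that “Simple reversibility does not fit both runs”, so it stepped a three-step picture by hand. My order is the same, but I let cedar climb towards s after 10 h, while the forecast has links decaying.

    links ⇌ isomer of the product (K = 0.550, k = 0.00370 min⁻¹)
    first end groups + second end groups ⇌ links + by-product (K = 35.0, k = 0.420 M⁻¹ min⁻¹)

At 10 h the flasks stand cedar > ash > larch > maple > elm, with cedar at 52.7% and elm at 13.9%; at 40 h they stand cedar > ash > larch > maple > elm, with cedar at 61.3%. In elm, the link-forming step had 68% of its turnover behind it by 1.00 h, and at 0.583 h links were made 6.23 times faster than used up. Links and isomer of the product then relaxed with a half-life of 1.11 h, shorter than 10 h, leaving elm at 10.0 h with 7.59% isomer and second end groups at 0.509% of their charge. A further flask like elm, charged with 0.085 M of first end groups, has r = 0.127; s × r gives 8.79%, and that flask holds 8.19%.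

The data are calculated with made-up constants.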